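**Retrosynthetic overview**

1. Numbering runs from the lactone carbonyl C1 to the methyl C12; ring A is the 5,6-dihydropyran-2-one (O, C1–C5) and ring B is the oxolane (O, C7, C8, C9, C10).
2. The route rests on ring B and its C11–C12 branch: the ring oxygen, C10 and C9 together with C11–C12 form the skeleton of a threonine-derived α-hydroxy acid, C7 with C6 attached is an aldehyde carbon, and C8 is one added methylene.
3. Ring B is therefore disconnected at C7–C8 and closed first, by an aluminium-mediated Petasis–Ferrier rearrangement of a cis-2,5-disubstituted 4-methylene-1,3-dioxolane built from O-benzyl-D-threonine, (R)-glyceraldehyde acetonide and Cp2TiMe2.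
4. The C9 oxygen is then excised, the C11 benzyl ether is exchanged for the silyl-protected caffeate, and the C5/C6 acetonide becomes a C6-silyloxy C5 aldehyde whose matched allylboration sets C5.
5. Ring A is closed last by ring-closing metathesis of the C5 acrylate with the allyl group (C2=C3), and one fluoride treatment frees the C6 hydroxyl and the catechol.

Key step: step 4

Remark: the C9 carbinol formed in the key step is drawn as the all-cis epimer expected from hydride delivery anti to both ring substituents; its configuration does not matter because C9 is deoxygenated two steps later.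
Remark: O-benzyl-D-threonine, (R)-2,3-O-isopropylideneglyceraldehyde (freshly distilled before use) and caffeic acid are taken as purchased.

**Route**

Step 1
Reactants: 1 O-benzyl-D-threonine
Product: 2 (2R,3S)-3-(benzyloxy)-2-hydroxybutanoic acid
Conditions: NaNO2, 1 M aq. H2SO4, 0 °C → rt
Reagents that add atoms: water, O
Why: Diazotisation of the α-amino acid gives a diazonium ion that the neighbouring carboxylate displaces to an α-lactone, which water opens with a second inversion, so the C10 hydroxyl should arrive with net retention (2R) while the C11 benzyl ether is inert to cold dilute acid.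

Step 2
Reactants: 2 (2R,3S)-3-(benzyloxy)-2-hydroxybutanoic acid; 3 (R)-2,3-O-isopropylideneglyceraldehyde
Product: 5 cis-dioxolanone (2R,5R)-5-[(1S)-1-(benzyloxy)ethyl]-2-[(4R)-2,2-dimethyl-1,3-dioxolan-4-yl]-1,3-dioxolan-4-one, via bis(trimethylsilyl) hydroxy acid 4 (not isolated)
Conditions: HMDS, THF, rt, then evaporation; 3, TMSOTf (10 mol%), CH2Cl2, −78 °C; pyridine quench
Reagents that add atoms: none
Why: Silyl-triflate-catalysed acetalisation of the bis-silylated α-hydroxy acid with the aldehyde expels hexamethyldisiloxane at −78 °C and should give the 2,5-cis dioxolanone under kinetic control (acetal carbon C7 cis to the C10 side chain), mildly enough for the acetonide and the epimerisable aldehyde.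

Step 3
Reactants: 5 cis-dioxolanone
Product: 6 (2R,5R)-5-[(1S)-1-(benzyloxy)ethyl]-2-[(4R)-2,2-dimethyl-1,3-dioxolan-4-yl]-4-methylidene-1,3-dioxolane (2,5-cis)
Conditions: Cp2TiMe2 (2.5 equiv), toluene, 65 °C, dark; filtration through basic alumina
Reagents that add atoms: dimethyltitanocene Cp2TiMe2, C[Ti](C)(C1C=CC=C1)C1C=CC=C1
Why: Petasis methylenation, in which thermolysis of Cp2TiMe2 generates Cp2Ti=CH2 that olefinates the lactone-type carbonyl through an oxatitanacyclobutane under non-acidic conditions, adding C8 without disturbing either acetal or any stereocentre.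

Step 4
Reactants: 6 cis-4-methylidene-1,3-dioxolane
Product: 8 (2S,3R,5R)-2-[(1S)-1-(benzyloxy)ethyl]-5-[(4R)-2,2-dimethyl-1,3-dioxolan-4-yl]oxolan-3-ol (all-cis), via oxolan-3-one 7 (not isolated)
Conditions: iBu3Al (4 equiv), CH2Cl2, −78 → −20 °C; aq. potassium sodium tartrate (KNaC4H4O6) work-up
Reagents that add atoms: none
Why: This is the Petasis–Ferrier rearrangement in its oxolane form, in which a trialkylaluminium converts a 4-methylene-1,3-dioxolane into an oxolane and reduces the new C3 carbonyl in the same flask. iBu3Al binds the vinylic acetal oxygen, the C7–O bond to that oxygen ionises because only this cleavage releases an aluminium enolate (O–C9=C8), and the enolate carbon C8 then attacks the oxocarbenium carbon C7, which stays tethered through the ring oxygen and C10. The oxolane (O, C7, C8, C9, C10) closes in a 5-(enolendo)-endo-trig aldol-type cyclisation, formally disfavoured but established for this aluminium-mediated rearrangement. The new stereocentre C7 is controlled by C10: an envelope transition state with the C10 side chain and the C7 dioxolanyl group both pseudo-equatorial should give the 2,5-cis oxolane, and since the acetal centre is planar in the oxocarbenium ion any trans-acetal present should converge on the same product. The aluminium-bound ketone 7 is then reduced by β-hydride transfer from an isobutyl group on the face opposite both ring substituents, so C10 is never left α to a free carbonyl and can neither epimerise nor eliminate benzyl alcohol. The step needs ionisation at C7 rather than at the acetonide and needs the benzyl ether and acetonide to survive, which the enolate leaving group, the low temperature and the short reaction time should secure.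

Step 5
Reactants: 8 all-cis oxolan-3-ol
Product: 9 S-methyl xanthate of 8 (O-alkyl S-methyl dithiocarbonate at C9)
Conditions: NaH, imidazole (cat.), THF, 0 °C; CS2; MeI, rt
Reagents that add atoms: carbon disulfide, S=C=S; iodomethane, CI
Why: Xanthate formation, in which the sodium alkoxide adds to CS2 and the dithiocarbonate salt is S-methylated, with no base-sensitive group in the molecule at this stage.

Step 6
Reactants: 9 S-methyl xanthate
Product: 10 (4R)-4-[(2R,5S)-5-[(1S)-1-(benzyloxy)ethyl]oxolan-2-yl]-2,2-dimethyl-1,3-dioxolane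
Conditions: Bu3SnH, AIBN (cat.), toluene, 110 °C; aq. KF work-up
Reagents that add atoms: none
Why: Barton–McCombie deoxygenation, in which the stannyl radical adds to the thiocarbonyl, the C9–O bond fragments and the secondary C9 radical is reduced by Bu3SnH, leaving C7 and C10 untouched because the β C–O bonds of the ring ether do not fragment.

Step 7
Reactants: 10 benzyl ether
Product: 11 (1S)-1-[(2S,5R)-5-[(4R)-2,2-dimethyl-1,3-dioxolan-4-yl]oxolan-2-yl]ethan-1-ol
Conditions: H2 (1 atm), Pd/C, EtOAc, rt
Reagents that add atoms: none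
Why: Hydrogenolysis of the benzylic C–O bond on palladium under neutral conditions should leave the acetonide and the oxolane intact, and it is placed before any alkene enters the molecule.

Step 8
Reactants: 12 caffeic acid
Product: 14 (E)-3-[3,4-bis(tert-butyldimethylsilyloxy)phenyl]prop-2-enoic acid, via tris(tert-butyldimethylsilyl) caffeate 13 (not isolated)
Conditions: TBSCl (3.3 equiv), imidazole, DMF, rt; then AcOH/THF/H2O (3:1:1), rt
Reagents that add atoms: tert-butyldimethylsilyl chloride, CC(C)(C)[Si](C)(C)Cl
Why: Silylation of both phenols and the acid, followed in the same flask by selective hydrolysis of the far more labile silyl ester, should leave the two aryl silyl ethers, which tolerate aqueous acetic acid.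

Step 9
Reactants: 11 C11 alcohol; 14 bis-silylated caffeic acid
Product: 15 C11 caffeate: (1S)-1-[(2S,5R)-5-[(4R)-2,2-dimethyl-1,3-dioxolan-4-yl]oxolan-2-yl]ethyl (E)-3-[3,4-bis(tert-butyldimethylsilyloxy)phenyl]prop-2-enoate
Conditions: DCC, DMAP, CH2Cl2, 0 °C → rt
Reagents that add atoms: none
Why: Steglich esterification through the O-acylisourea and the acylpyridinium ion acylates the C11 hydroxyl at oxygen, so C11 keeps its configuration and the E-alkene is not touched.

Step 10
Reactants: 15 acetonide caffeate
Product: 16 C5,C6-diol: (1S)-1-[(2S,5R)-5-[(1R)-1,2-dihydroxyethyl]oxolan-2-yl]ethyl (E)-3-[3,4-bis(tert-butyldimethylsilyloxy)phenyl]prop-2-enoate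
Conditions: AcOH/H2O/THF (3:1:1), 40 °C
Reagents that add atoms: none
Why: Acid-catalysed hydrolysis of the terminal isopropylidene acetal, under which the cinnamate ester and the aryl silyl ethers are expected to persist.

Step 11
Reactants: 16 C5,C6-diol
Product: 17 C5,C6-bis(triethylsilyl) ether of 16
Conditions: TESOTf (2.5 equiv), 2,6-lutidine, CH2Cl2, −78 → 0 °C
Reagents that add atoms: triethylsilyl trifluoromethanesulfonate, CC[Si](CC)(CC)OS(=O)(=O)C(F)(F)F
Why: A silyl triflate with a hindered pyridine base silylates the primary and the hindered secondary hydroxyl alike, and the aryl silyl ethers and the ester are not affected by 2,6-lutidine.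

Step 12
Reactants: 17 bis(triethylsilyl) ether
Product: 18 C5 aldehyde carrying the C6 triethylsilyl ether (configuration at C6 unchanged)
Conditions: (COCl)2, DMSO, CH2Cl2, −78 → −30 °C; Et3N, −78 → 0 °C; used crude
Reagents that add atoms: none
Why: Swern oxidation applied directly to a primary triethylsilyl ether, in which the chlorosulfonium reagent cleaves the unhindered primary O–Si bond selectively and the alkoxysulfonium ion collapses to the aldehyde on addition of base, while the secondary C6 silyl ether remains in place.

Step 13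
Reactants: 18 C6-silyloxy C5 aldehyde
Product: 19 homoallylic alcohol (free C5–OH, 5,6-anti as in the target; C6 triethylsilyl ether; terminal alkene C3=CH2)
Conditions: (S,S)-diisopropyl tartrate allylboronate (1.5 equiv), 4 Å molecular sieves, toluene, −78 °C; aq. NaHCO3 work-up
Reagents that add atoms: diisopropyl (4S,5S)-2-allyl-1,3,2-dioxaborolane-4,5-dicarboxylate, C=CCB1O[C@H](C(=O)OC(C)C)[C@@H](C(=O)OC(C)C)O1
Why: Roush asymmetric allylboration through a chair Zimmerman–Traxler transition state, in which the (S,S)-tartrate reagent delivers allyl to the Re face of the aldehyde, the same face favoured by the Felkin–Anh/Cornforth preference of the C6-silyloxy aldehyde (matched pair), which should set C5 with the 5,6-anti relationship of the target, and the non-oxidative work-up spares the ester and the aryl silyl ethers.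

Step 14
Reactants: 19 homoallylic alcohol
Product: 20 C5 acrylate of 19
Conditions: acryloyl chloride, iPr2NEt, DMAP (cat.), CH2Cl2, −20 → 0 °C
Reagents that add atoms: acryloyl chloride, C=CC(=O)Cl
Why: O-Acylation of the C5 hydroxyl with the acid chloride and a hindered amine at low temperature, conditions under which silyl migration from C6 and acrylate polymerisation should be minimal.

Step 15
Reactants: 20 acrylate diene
Product: 21 fully silylated target (ring A closed; C6 triethylsilyl ether; catechol bis-TBS ether)
Conditions: second-generation Grubbs catalyst (H2IMes)(PCy3)Cl2Ru=CHPh (5 mol%), CH2Cl2 (2 mM), 40 °C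
Reagents that add atoms: none
Why: Ring-closing metathesis, in which the ruthenium carbene loads at the terminal C3 alkene and closes onto the acrylate to give the six-membered lactone with its ring-enforced Z alkene, the conjugated 1,2-disubstituted cinnamate alkene being far less reactive and high dilution suppressing intermolecular metathesis.

Step 16
Reactants: 21 fully silylated target
Product: 22 CNP0300981.1
Conditions: Bu4NF, AcOH (1:1.2), THF, 0 °C → rt
Reagents that add atoms: none
Why: Fluoride cleaves the two aryl Si–O bonds and the secondary Si–O bond at C6, and acetic acid buffering keeps the catechol protonated so that the unsaturated lactone and the cinnamate ester should survive.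

**Compound list**

1 | O-benzyl-D-threonine | C[C@H](OCc1ccccc1)[C@@H](N)C(=O)O | starting material
2 | (2R,3S)-3-(benzyloxy)-2-hydroxybutanoic acid | C[C@H](OCc1ccccc1)[C@@H](O)C(=O)O | intermediate
3 | (R)-2,3-O-isopropylideneglyceraldehyde | O=C[C@H]1COC(C)(C)O1 | starting material
4 | trimethylsilyl (2R,3S)-3-(benzyloxy)-2-(trimethylsilyloxy)butanoate | C[C@H](OCc1ccccc1)[C@@H](O[Si](C)(C)C)C(=O)O[Si](C)(C)C | intermediate
5 | (2R,5R)-5-[(1S)-1-(benzyloxy)ethyl]-2-[(4R)-2,2-dimethyl-1,3-dioxolan-4-yl]-1,3-dioxolan-4-one (2,5-cis) | C[C@H](OCc1ccccc1)[C@H]1O[C@@H]([C@H]2COC(C)(C)O2)OC1=O | intermediate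
6 | (2R,5R)-5-[(1S)-1-(benzyloxy)ethyl]-2-[(4R)-2,2-dimethyl-1,3-dioxolan-4-yl]-4-methylidene-1,3-dioxolane (2,5-cis) | C[C@H](OCc1ccccc1)[C@H]1O[C@@H]([C@H]2COC(C)(C)O2)OC1=C | intermediate
7 | (2R,5R)-2-[(1S)-1-(benzyloxy)ethyl]-5-[(4R)-2,2-dimethyl-1,3-dioxolan-4-yl]oxolan-3-one (2,5-cis) | C[C@H](OCc1ccccc1)[C@@H]1C(=O)C[C@H]([C@H]2COC(C)(C)O2)O1 | intermediate
8 | (2S,3R,5R)-2-[(1S)-1-(benzyloxy)ethyl]-5-[(4R)-2,2-dimethyl-1,3-dioxolan-4-yl]oxolan-3-ol (all-cis) | C[C@H](OCc1ccccc1)[C@@H]1[C@H](O)C[C@H]([C@H]2COC(C)(C)O2)O1 | intermediate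
9 | S-methyl xanthate of 8 at C9 | C[C@H](OCc1ccccc1)[C@@H]1[C@H](OC(=S)SC)C[C@H]([C@H]2COC(C)(C)O2)O1 | intermediate
10 | (4R)-4-[(2R,5S)-5-[(1S)-1-(benzyloxy)ethyl]oxolan-2-yl]-2,2-dimethyl-1,3-dioxolane | C[C@H](OCc1ccccc1)[C@@H]1CC[C@H]([C@H]2COC(C)(C)O2)O1 | intermediate
11 | (1S)-1-[(2S,5R)-5-[(4R)-2,2-dimethyl-1,3-dioxolan-4-yl]oxolan-2-yl]ethan-1-ol | C[C@H](O)[C@@H]1CC[C@H]([C@H]2COC(C)(C)O2)O1 | intermediate
12 | caffeic acid | OC(=O)/C=C/c1ccc(O)c(O)c1 | starting material
13 | tert-butyldimethylsilyl (E)-3-[3,4-bis(tert-butyldimethylsilyloxy)phenyl]prop-2-enoate | CC(C)(C)[Si](C)(C)OC(=O)/C=C/c1ccc(O[Si](C)(C)C(C)(C)C)c(O[Si](C)(C)C(C)(C)C)c1 | intermediate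
14 | (E)-3-[3,4-bis(tert-butyldimethylsilyloxy)phenyl]prop-2-enoic acid | OC(=O)/C=C/c1ccc(O[Si](C)(C)C(C)(C)C)c(O[Si](C)(C)C(C)(C)C)c1 | intermediate
15 | C11 bis-TBS-caffeate with C5/C6 acetonide | C[C@H](OC(=O)/C=C/c1ccc(O[Si](C)(C)C(C)(C)C)c(O[Si](C)(C)C(C)(C)C)c1)[C@@H]1CC[C@H]([C@H]2COC(C)(C)O2)O1 | intermediate
16 | C11 bis-TBS-caffeate with free C5,C6-diol | C[C@H](OC(=O)/C=C/c1ccc(O[Si](C)(C)C(C)(C)C)c(O[Si](C)(C)C(C)(C)C)c1)[C@@H]1CC[C@H]([C@H](O)CO)O1 | intermediate
17 | C5,C6-bis(triethylsilyl) ether of 16 | C[C@H](OC(=O)/C=C/c1ccc(O[Si](C)(C)C(C)(C)C)c(O[Si](C)(C)C(C)(C)C)c1)[C@@H]1CC[C@H]([C@H](O[Si](CC)(CC)CC)CO[Si](CC)(CC)CC)O1 | intermediate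
18 | C5 aldehyde with C6 triethylsilyl ether | C[C@H](OC(=O)/C=C/c1ccc(O[Si](C)(C)C(C)(C)C)c(O[Si](C)(C)C(C)(C)C)c1)[C@@H]1CC[C@H]([C@H](O[Si](CC)(CC)CC)C=O)O1 | intermediate
19 | homoallylic alcohol (C5–OH, 5,6-anti, C6 triethylsilyl ether) | C[C@H](OC(=O)/C=C/c1ccc(O[Si](C)(C)C(C)(C)C)c(O[Si](C)(C)C(C)(C)C)c1)[C@@H]1CC[C@H]([C@H](O[Si](CC)(CC)CC)[C@H](O)CC=C)O1 | intermediate
20 | C5 acrylate of 19 | C[C@H](OC(=O)/C=C/c1ccc(O[Si](C)(C)C(C)(C)C)c(O[Si](C)(C)C(C)(C)C)c1)[C@@H]1CC[C@H]([C@H](O[Si](CC)(CC)CC)[C@H](OC(=O)C=C)CC=C)O1 | intermediate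
21 | target with C6 triethylsilyl ether and catechol bis-TBS ether | C[C@H](OC(=O)/C=C/c1ccc(O[Si](C)(C)C(C)(C)C)c(O[Si](C)(C)C(C)(C)C)c1)[C@@H]1CC[C@H]([C@H](O[Si](CC)(CC)CC)[C@H]2CC=CC(=O)O2)O1 | intermediate
22 | CNP0300981.1 | C[C@H](OC(=O)/C=C/c1ccc(O)c(O)c1)[C@@H]1CC[C@H]([C@H](O)[C@H]2CC=CC(=O)O2)O1 | target

**Step count**

Total steps: 16. Longest linear sequence: 15 (steps 1–7 and 9–16, from 1); step 8 is a one-step side branch.

**Steps most likely to fail**

1. Step 4. The C7 oxocarbenium ion is destabilised by the C6 oxygen, so ionisation may be slow. The alane may instead be sequestered by chelation to the acetonide or benzyl ether oxygens, or may open the acetonide reductively. The 5-endo closure may also be outrun by fragmentation, or may lose 2,5-cis control. Fallback with known chemistry, setting out from 2 and 3 and returning at 10: the oxolane is closed by an intramolecular Williamson displacement instead of a C7–C8 bond formation on an acetal. Acid 2 is esterified (MeOH, SOCl2) to the methyl ester F1 and silylated (TBSCl, imidazole, DMF) to the silyl ether F2. Half-reduction (iBu2AlH, CH2Cl2, −78 °C) gives the aldehyde F3, and the Ohira–Bestmann reagent (K2CO3, MeOH) homologates it to the terminal alkyne F4, which now carries C8. Lithiated F4 (nBuLi, THF, −78 °C) adds to aldehyde 3 under Felkin–Anh control to give mainly the 6,7-anti propargylic alcohol F5, the minor C7 epimer being removed by chromatography. Hydrogenation of the alkyne over PtO2 in EtOAc, which should spare the benzyl ether, gives the saturated alcohol F6, and MsCl/Et3N gives the C7 mesylate F7. Bu4NF in THF (rt → 50 °C) removes the C10 silyl group to give the hydroxy mesylate F8, whose C10 oxygen displaces the mesylate in a 5-exo-tet closure with inversion at C7, giving the 7,10-cis oxolane 10.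

2. Step 13. Facial selectivity may be insufficient if the syn C6/C7 dioxygenation pattern works against the α-silyloxy preference, and a slow addition would give time for C6 epimerisation or 6→5 silyl migration. Fallback, setting out from 18 and returning at 19: the control element is changed from a reagent-controlled closed transition state to substrate control in an open one. Allyltributylstannane (allylSnBu3) with BF3·OEt2 in CH2Cl2 at −78 °C adds through a Felkin–Anh transition state with the C6–O bond antiperiplanar to the incoming nucleophile, which favours the same 5,6-anti alcohol 19; this fallback makes no new compound (F0).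

3. Step 12. Both silyl ethers may be cleaved unselectively, or the primary one may be cleaved incompletely, and C6 may epimerise during the amine step. Fallback, setting out from 17 and returning at 18: deprotection and oxidation are separated. PPTS in MeOH/CH2Cl2 at −10 °C removes only the primary silyl group to give the primary alcohol F9, which is oxidised with Dess–Martin periodinane buffered with NaHCO3 in CH2Cl2 to aldehyde 18 without exposure to amine base.

**Further compounds**

F1 | step 4 | methyl (2R,3S)-3-(benzyloxy)-2-hydroxybutanoate | C[C@H](OCc1ccccc1)[C@@H](O)C(=O)OC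
F2 | step 4 | methyl (2R,3S)-3-(benzyloxy)-2-(tert-butyldimethylsilyloxy)butanoate | C[C@H](OCc1ccccc1)[C@@H](O[Si](C)(C)C(C)(C)C)C(=O)OC
F3 | step 4 | (2R,3S)-3-(benzyloxy)-2-(tert-butyldimethylsilyloxy)butanal | C[C@H](OCc1ccccc1)[C@@H](O[Si](C)(C)C(C)(C)C)C=O
F4 | step 4 | terminal alkyne (C8≡C9) with C10 silyl ether and C11 benzyl ether | C[C@H](OCc1ccccc1)[C@@H](O[Si](C)(C)C(C)(C)C)C#C
F5 | step 4 | 6,7-anti propargylic alcohol from F4 and 3 | C[C@H](OCc1ccccc1)[C@@H](O[Si](C)(C)C(C)(C)C)C#C[C@H](O)[C@H]1COC(C)(C)O1
F6 | step 4 | saturated C7 alcohol | C[C@H](OCc1ccccc1)[C@@H](O[Si](C)(C)C(C)(C)C)CC[C@H](O)[C@H]1COC(C)(C)O1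
F7 | step 4 | C7 mesylate with C10 silyl ether | C[C@H](OCc1ccccc1)[C@@H](O[Si](C)(C)C(C)(C)C)CC[C@H](OS(C)(=O)=O)[C@H]1COC(C)(C)O1
F8 | step 4 | C10 hydroxy C7 mesylate | C[C@H](OCc1ccccc1)[C@@H](O)CC[C@H](OS(C)(=O)=O)[C@H]1COC(C)(C)O1
F0 | step 13 | none | none
F9 | step 12 | primary C5 alcohol with C6 triethylsilyl ether | C[C@H](OC(=O)/C=C/c1ccc(O[Si](C)(C)C(C)(C)C)c(O[Si](C)(C)C(C)(C)C)c1)[C@@H]1CC[C@H]([C@H](O[Si](CC)(CC)CC)CO)O1
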